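**Retrosynthetic overview**
- No ring is formed: rings A, B and C are the benzene rings of three commercial gallic-acid-level building blocks. Only the two depside C–O bonds are made.
- Last bond made (key step): the acyl C–O bond between the ring B carbonyl and a meta oxygen of ring A, formed on an otherwise unprotected gallate ester.
- First bond made: the acyl C–O bond between the ring C carbonyl and the para oxygen of ring B, formed on a ring B aldehyde that is then oxidised to the acid.
- Order: free the para phenol of ring B → ring C–ring B ester → CHO to CO2H → ring B–ring A ester → global hydrogenolysis.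

Assumption: the target has no stereocentre or other stereogenic element, so it is achiral and no step has to control configuration.

**Step 1**
Reactants: 1 3,4,5-tris(benzyloxy)benzaldehyde
Product: 2 3,5-bis(benzyloxy)-4-hydroxybenzaldehyde
Conditions: BCl3 (1.3 equiv, 1 M in CH2Cl2), CH2Cl2, −78 → −40 °C, 1 h; H2O
Reagents that add atoms: none
Why: Lewis-acid ether cleavage (BCl3 dealkylation) should be selective for the 4-benzyl ether because it is the only one para to the formyl group (BCl3 bound at C=O makes the 4-oxygen a vinylogous carboxylate leaving group for chloride attack at its benzylic carbon) and the only one twisted out of plane by two ortho substituents, the same bias that turns 3,4,5-trialkoxybenzaldehydes into 4-hydroxy-3,5-dialkoxybenzaldehydes.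

**Step 2**
Reactants: 3 3,4,5-tris(benzyloxy)benzoic acid; 2 3,5-bis(benzyloxy)-4-hydroxybenzaldehyde
Product: 5 2,6-bis(benzyloxy)-4-formylphenyl 3,4,5-tris(benzyloxy)benzoate, via acid chloride 4 (not isolated)
Conditions: 3, (COCl)2 (1.3 equiv), DMF (cat.), CH2Cl2, 0 °C → rt, evaporate; then 2, Et3N (1.5 equiv), DMAP (0.1 equiv), CH2Cl2, 0 °C → rt
Reagents that add atoms: none
Why: Acid chloride formation followed by DMAP-catalysed nucleophilic acyl substitution (Einhorn-type phenol acylation) at the only hydroxyl of 2; the formyl group serves as a masked carboxyl, so no acid/phenol competition arises.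

**Step 3**
Reactants: 5 2,6-bis(benzyloxy)-4-formylphenyl 3,4,5-tris(benzyloxy)benzoate
Product: 6 3,5-bis(benzyloxy)-4-{[3,4,5-tris(benzyloxy)benzoyl]oxy}benzoic acid
Conditions: NaClO2 (2 equiv), NaH2PO4 (2 equiv), 2-methyl-2-butene (10 equiv), THF/t-BuOH/H2O (2:2:1), 0 °C → rt
Reagents that add atoms: sodium chlorite, [Na+].[O-]Cl=O
Why: Pinnick oxidation converts the aromatic aldehyde to the acid at about pH 4, where the hindered aryl ester and the benzyl ethers are untouched and 2-methyl-2-butene traps HOCl before it can chlorinate the electron-rich rings.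

**Step 4**
Reactants: 7 gallic acid (3,4,5-trihydroxybenzoic acid); 8 benzyl bromide
Product: 9 benzyl gallate (benzyl 3,4,5-trihydroxybenzoate)
Conditions: KHCO3 (1.1 equiv), DMF, rt → 40 °C, 16 h
Reagents that add atoms: none
Why: Chemoselective carboxylate O-alkylation (SN2): KHCO3 deprotonates only the carboxylic acid (pKa about 4.4) and not the phenols (pKa about 9 and above), so benzyl bromide gives the benzyl ester and leaves the three hydroxyls free.

**Step 5**
Reactants: 6 3,5-bis(benzyloxy)-4-{[3,4,5-tris(benzyloxy)benzoyl]oxy}benzoic acid; 9 benzyl gallate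
Product: 13 benzyl 3-{[3,5-bis(benzyloxy)-4-{[3,4,5-tris(benzyloxy)benzoyl]oxy}benzoyl]oxy}-4,5-dihydroxybenzoate, via acid chloride 10 (not isolated), via gallate boronate 11 (not isolated), via acylated boronate 12 (not isolated)
Conditions: a) 6, (COCl)2 (1.3 equiv), DMF (cat.), CH2Cl2, 0 °C → rt, evaporate; b) 9 (1.2 equiv), PhB(OH)2 (1.25 equiv), toluene, Dean–Stark reflux, 1 h; c) add 10 in CH2Cl2, i-Pr2NEt (1.5 equiv), −20 → 0 °C; d) pinacol (2 equiv), AcOH (1 equiv), rt, 1 h
Reagents that add atoms: none
Why: Proposed new method: boronate-templated site-selective mono-O-acylation of an unprotected gallate ester — PhB(OH)2 condenses with a vicinal pair of hydroxyls of 9 to the five-membered dioxaborole 11, and because every vicinal pair contains the para oxygen, exactly one meta hydroxyl stays free while the two boron-bound oxygens are deactivated by O-to-B π donation; the hindered base i-Pr2NEt (which does not turn the boronate into a nucleophilic borate) lets this single OH attack acid chloride 10 by nucleophilic acyl substitution, the 1:1 boron stoichiometry with 10 as limiting reagent excludes diacylation, any para ester formed by leakage would drift to the thermodynamically preferred meta position, and pinacol then removes boron under neutral conditions; the closest known reaction types are transient boronic-ester masking of cis-1,2-diols in carbohydrate acylation and borate-controlled meta-O-alkylation of gallic acid.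

**Step 6**
Reactants: 13 benzyl 3-{[3,5-bis(benzyloxy)-4-{[3,4,5-tris(benzyloxy)benzoyl]oxy}benzoyl]oxy}-4,5-dihydroxybenzoate
Product: 14 3-{[3,5-dihydroxy-4-{[3,4,5-trihydroxybenzoyl]oxy}benzoyl]oxy}-4,5-dihydroxybenzoic acid (target)
Conditions: H2 (1 atm), 10% Pd/C, THF, rt, 4 h; filter (Celite), evaporate below 30 °C, C18 or Sephadex LH-20 (no base, no MeOH)
Reagents that add atoms: none
Why: Catalytic hydrogenolysis removes the five benzyl ethers and the benzyl ester under neutral, aprotic conditions that leave both aryl ester (depside) bonds intact and give no base to drive acyl migration; no stereocentre is present or formed.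

**Compound list**
1 | 3,4,5-tris(benzyloxy)benzaldehyde | O=Cc1cc(OCc2ccccc2)c(OCc2ccccc2)c(OCc2ccccc2)c1 | starting material
2 | 3,5-bis(benzyloxy)-4-hydroxybenzaldehyde | O=Cc1cc(OCc2ccccc2)c(O)c(OCc2ccccc2)c1 | intermediate
3 | 3,4,5-tris(benzyloxy)benzoic acid | OC(=O)c1cc(OCc2ccccc2)c(OCc2ccccc2)c(OCc2ccccc2)c1 | starting material
4 | 3,4,5-tris(benzyloxy)benzoyl chloride | ClC(=O)c1cc(OCc2ccccc2)c(OCc2ccccc2)c(OCc2ccccc2)c1 | intermediate
5 | 2,6-bis(benzyloxy)-4-formylphenyl 3,4,5-tris(benzyloxy)benzoate | O=Cc1cc(OCc2ccccc2)c(OC(=O)c2cc(OCc3ccccc3)c(OCc3ccccc3)c(OCc3ccccc3)c2)c(OCc2ccccc2)c1 | intermediate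
6 | 3,5-bis(benzyloxy)-4-{[3,4,5-tris(benzyloxy)benzoyl]oxy}benzoic acid | OC(=O)c1cc(OCc2ccccc2)c(OC(=O)c2cc(OCc3ccccc3)c(OCc3ccccc3)c(OCc3ccccc3)c2)c(OCc2ccccc2)c1 | intermediate
7 | gallic acid (3,4,5-trihydroxybenzoic acid) | OC(=O)c1cc(O)c(O)c(O)c1 | starting material
8 | benzyl bromide | BrCc1ccccc1 | starting material
9 | benzyl gallate (benzyl 3,4,5-trihydroxybenzoate) | O=C(OCc1ccccc1)c1cc(O)c(O)c(O)c1 | intermediate
10 | 3,5-bis(benzyloxy)-4-{[3,4,5-tris(benzyloxy)benzoyl]oxy}benzoyl chloride | ClC(=O)c1cc(OCc2ccccc2)c(OC(=O)c2cc(OCc3ccccc3)c(OCc3ccccc3)c(OCc3ccccc3)c2)c(OCc2ccccc2)c1 | intermediate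
11 | benzyl 7-hydroxy-2-phenyl-1,3,2-benzodioxaborole-5-carboxylate | O=C(OCc1ccccc1)c1cc(O)c2OB(c3ccccc3)Oc2c1 | intermediate
12 | benzyl 7-{[3,5-bis(benzyloxy)-4-{[3,4,5-tris(benzyloxy)benzoyl]oxy}benzoyl]oxy}-2-phenyl-1,3,2-benzodioxaborole-5-carboxylate | O=C(OCc1ccccc1)c1cc(OC(=O)c2cc(OCc3ccccc3)c(OC(=O)c3cc(OCc4ccccc4)c(OCc4ccccc4)c(OCc4ccccc4)c3)c(OCc3ccccc3)c2)c2OB(c3ccccc3)Oc2c1 | intermediate
13 | benzyl 3-{[3,5-bis(benzyloxy)-4-{[3,4,5-tris(benzyloxy)benzoyl]oxy}benzoyl]oxy}-4,5-dihydroxybenzoate | O=C(OCc1ccccc1)c1cc(O)c(O)c(OC(=O)c2cc(OCc3ccccc3)c(OC(=O)c3cc(OCc4ccccc4)c(OCc4ccccc4)c(OCc4ccccc4)c3)c(OCc3ccccc3)c2)c1 | intermediate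
14 | 3-{[3,5-dihydroxy-4-{[3,4,5-trihydroxybenzoyl]oxy}benzoyl]oxy}-4,5-dihydroxybenzoic acid (CNP0317472.0) | O=C(O)c1cc(O)c(O)c(OC(=O)c2cc(O)c(OC(=O)c3cc(O)c(O)c(O)c3)c(O)c2)c1 | target

**Totals**
Total step count: 6. Longest linear sequence: 5 steps (steps 1, 2, 3, 5, 6); step 4 is a one-step side branch.

**Steps most likely to fail**

Step 1 (selective para debenzylation; risk of over-cleavage of a neighbouring benzyl ether or ring benzylation). The fallback replaces selective deprotection by selective protection. It sets out from benzyl bromide 8 and comes back at 2. Commercial 3,4,5-trihydroxybenzaldehyde F1 is alkylated at its most acidic, para hydroxyl (allyl bromide 1.05 equiv, NaHCO3, NaI, DMF, 40 °C) to give 4-(allyloxy)-3,5-dihydroxybenzaldehyde F2. Benzyl bromide 8 (2.3 equiv), K2CO3, DMF, rt then gives 4-(allyloxy)-3,5-bis(benzyloxy)benzaldehyde F3. Allyl transfer with Pd(PPh3)4 (2 mol%) and TolSO2Na (sodium p-toluenesulfinate) in THF/MeOH at rt returns 2. All three operations are standard (weak-base para-selective alkylation, Williamson etherification, Tsuji–Trost deallylation).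

Step 5 (the proposed boronate-templated acylation; risks are incomplete masking, borate-mediated acylation at a boron-bound oxygen, or diacylation). The fallback uses a conventional covalent protecting group. It sets out from 9 and comes back at the target 14, bypassing 13. Benzyl gallate 9 is heated with Ph2CCl2 (1.2 equiv, neat, 170 °C, 15 min) to give benzyl 7-hydroxy-2,2-diphenyl-1,3-benzodioxole-5-carboxylate F4, which has a single free meta hydroxyl. F4 is acylated with acid chloride 10 (made from 6 as in step 5; i-Pr2NEt, DMAP, CH2Cl2, 0 °C → rt) to give benzyl 7-{[3,5-bis(benzyloxy)-4-{[3,4,5-tris(benzyloxy)benzoyl]oxy}benzoyl]oxy}-2,2-diphenyl-1,3-benzodioxole-5-carboxylate F5. H2 (1 atm), Pd(OH)2/C, THF, rt then removes all benzyl groups and the diphenylmethylene ketal in one operation to give 14.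

Step 6 (global deprotection; the risk is migration of the ring C acyl group from the para to a meta oxygen of ring B, or air oxidation, while the free polyphenol sits on the catalyst). The fallback replaces reductive hydrogenolysis by Lewis-acid benzyl transfer to an arene scavenger in a strictly acidic medium, where phenoxide-driven acyl migration cannot occur. It sets out from 13 and comes back at 14: BCl3 (12 equiv), pentamethylbenzene (18 equiv), CH2Cl2, −78 → −20 °C, quench with wet THF, C18 chromatography. New compounds on this way: none F0.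

**Further compounds**
F1 | step 1 | 3,4,5-trihydroxybenzaldehyde | O=Cc1cc(O)c(O)c(O)c1
F2 | step 1 | 4-(allyloxy)-3,5-dihydroxybenzaldehyde | C=CCOc1c(O)cc(C=O)cc1O
F3 | step 1 | 4-(allyloxy)-3,5-bis(benzyloxy)benzaldehyde | C=CCOc1c(OCc2ccccc2)cc(C=O)cc1OCc1ccccc1
F4 | step 5 | benzyl 7-hydroxy-2,2-diphenyl-1,3-benzodioxole-5-carboxylate | O=C(OCc1ccccc1)c1cc(O)c2OC(c3ccccc3)(c3ccccc3)Oc2c1
F5 | step 5 | benzyl 7-{[3,5-bis(benzyloxy)-4-{[3,4,5-tris(benzyloxy)benzoyl]oxy}benzoyl]oxy}-2,2-diphenyl-1,3-benzodioxole-5-carboxylate | O=C(OCc1ccccc1)c1cc(OC(=O)c2cc(OCc3ccccc3)c(OC(=O)c3cc(OCc4ccccc4)c(OCc4ccccc4)c(OCc4ccccc4)c3)c(OCc3ccccc3)c2)c2OC(c3ccccc3)(c3ccccc3)Oc2c1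
F0 | step 6 | none | none
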